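Assumption: carbons are numbered as in germacranes (C1 ketone, C4=C5 olefin, C6 lactone oxygen, C7, C8 angelate, C10 carbinol, C11–C13 methylene lactone), and D-lactic acid and D-mannitol-derived (R)-glyceraldehyde acetonide are taken as commercial.

## Retrosynthetic overview

1. Target 27 ⇒ seco-diene 26 by ring-closing metathesis at the C4=C5 (Z) olefin; the ten-membered carbocycle is the last ring formed.
2. 26 ⇒ 21 by turning C5 (CH2OTBS) into a vinyl group and by Mitsunobu inversion/esterification of the 8α-carbinol with angelic acid.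
3. 21 ⇒ keto-aldehyde 12 + bromobutenolide 19: the C7–C8 bond is made by an electrochemical zinc Barbier allylation that sets C7 and C8 and unveils the α-methylene lactone (the first ring, already present in 19).
4. 19 ⇒ (R)-glyceraldehyde acetonide 13 + methyl acrylate 14 (Baylis–Hillman, lactonisation, transposing bromination); C6 is bought.
5. 12 ⇒ (R)-lactic acid 1 via Seebach dioxolanone 3, ethylene sulfate 4 and the lithium reagent from bromide 9; C10 comes from lactate.

## Route

Step 1
Reactants: 1 (R)-lactic acid; 2 pivaldehyde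
Product: 3 (2R,5R)-2-tert-butyl-5-methyl-1,3-dioxolan-4-one
Conditions: TsOH·H2O (cat.), H2SO4 (cat.), pentane, reflux, Dean–Stark; recrystallise at −78 °C
Reagents that add atoms: none
Why: Acid-catalysed acetalisation (Seebach dioxolanone formation) gives the favoured cis acetal, so the new acetal centre is fixed by the lactate stereocentre and the cis isomer is purified by crystallisation.

Step 2
Reactants: 3 (2R,5R)-2-tert-butyl-5-methyl-1,3-dioxolan-4-one; 4 ethylene sulfate (1,3,2-dioxathiolane 2,2-dioxide)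
Product: 8 (3S)-3-hydroxy-3-methyloxolan-2-one, via lithium dioxolenolate 5 (not isolated), via lithium alkyl sulfate 6 (not isolated), via hydroxyethyl dioxolanone 7 (not isolated)
Conditions: LiN(iPr)2, THF, −78 °C; 4, −78 → −20 °C; then 20% aq H2SO4, 40 °C
Reagents that add atoms: none
Why: Seebach self-regeneration-of-stereocentres alkylation: enolate 5 is alkylated by the cyclic sulfate anti to the tert-butyl group, which sets the C10 quaternary carbinol, and acid hydrolysis of 6 frees alcohol 7, which translactonises with loss of pivaldehyde.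

Step 3
Reactants: 8 (3S)-3-hydroxy-3-methyloxolan-2-one; 9 4-bromo-2-methylbut-1-ene
Product: 11 (3S)-1,3-dihydroxy-3,7-dimethyloct-7-en-4-one (in equilibrium with its five-membered hemiketal), via 3-methylbut-3-enyllithium 10 (not isolated)
Conditions: 9, Li granules, Et2O, −20 °C; then 8 (0.45 equiv), THF, −78 °C; H2O quench
Reagents that add atoms: none
Why: Mono-addition of an organolithium to a lactone: the first equivalent deprotonates the tertiary hydroxyl and the dilithiated tetrahedral adduct is stable at −78 °C, so over-addition is suppressed and no stereocentre is touched.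

Step 4
Reactants: 11 (3S)-1,3-dihydroxy-3,7-dimethyloct-7-en-4-one
Product: 12 (3S)-3-hydroxy-3,7-dimethyl-4-oxooct-7-enal
Conditions: TEMPO (10 mol %), PhI(OAc)2, CH2Cl2, 0 → 23 °C
Reagents that add atoms: none
Why: Oxoammonium (TEMPO) oxidation is selective for the primary alcohol of the open-chain form; the tertiary alcohol, the ketone and the 1,1-disubstituted olefin are inert and the hemiketal cannot be over-oxidised.

Step 5
Reactants: 13 (R)-2,2-dimethyl-1,3-dioxolane-4-carbaldehyde; 14 methyl acrylate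
Product: 15 methyl 2-{[(4R)-2,2-dimethyl-1,3-dioxolan-4-yl](hydroxy)methyl}prop-2-enoate (both carbinol epimers)
Conditions: DABCO (0.5 equiv), dioxane/H2O (1:1), 23 °C, 3–5 d
Reagents that add atoms: none
Why: Morita–Baylis–Hillman reaction; the new carbinol forms as an epimer mixture that does not matter because this centre becomes sp2 in step 8.

Step 6
Reactants: 15 methyl 2-{[(4R)-2,2-dimethyl-1,3-dioxolan-4-yl](hydroxy)methyl}prop-2-enoate
Product: 17 (5R)-4-hydroxy-5-(hydroxymethyl)-3-methylideneoxolan-2-one (both C4 epimers), via methyl trihydroxy ester 16 (not isolated)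
Conditions: CF3CO2H/H2O (4:1), 0 → 23 °C; toluene azeotrope
Reagents that add atoms: none
Why: Acetonide hydrolysis followed by γ-lactonisation of the secondary (C6) hydroxyl onto the methyl ester, the five-membered lactone being favoured over the six-membered one; C6 is untouched.

Step 7
Reactants: 17 (5R)-4-hydroxy-5-(hydroxymethyl)-3-methylideneoxolan-2-one
Product: 18 (5R)-5-({[tert-butyl(dimethyl)silyl]oxy}methyl)-4-hydroxy-3-methylideneoxolan-2-one (both C4 epimers)
Conditions: TBSCl (1.05 equiv), imidazole, CH2Cl2, −20 → 0 °C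
Reagents that add atoms: tert-butyl(chloro)dimethylsilane (TBSCl), CC(C)(C)[Si](C)(C)Cl
Why: Silyl ether formation is selective for the primary over the secondary allylic hydroxyl on steric grounds.

Step 8
Reactants: 18 (5R)-5-({[tert-butyl(dimethyl)silyl]oxy}methyl)-4-hydroxy-3-methylideneoxolan-2-one
Product: 19 (5S)-3-(bromomethyl)-5-({[tert-butyl(dimethyl)silyl]oxy}methyl)furan-2(5H)-one
Conditions: NBS, Me2S, CH2Cl2, −20 → 23 °C
Reagents that add atoms: N-bromosuccinimide, O=C1CCC(=O)N1Br
Why: Corey–Kim-type bromination of the Baylis–Hillman allylic alcohol with allylic transposition (SN2′) gives the conjugated butenolide, converging both C7 epimers; C6 is untouched (the descriptor changes only through priorities).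

Step 9
Reactants: 12 (3S)-3-hydroxy-3,7-dimethyl-4-oxooct-7-enal; 19 (5S)-3-(bromomethyl)-5-({[tert-butyl(dimethyl)silyl]oxy}methyl)furan-2(5H)-one
Product: 21 (4R,5S)-5-({[tert-butyl(dimethyl)silyl]oxy}methyl)-4-[(1S,3S)-1,3-dihydroxy-3,7-dimethyl-4-oxooct-7-en-1-yl]-3-methylideneoxolan-2-one, via allylzinc bromide 20 (not isolated)
Conditions: undivided cell, Zn anode, glassy-carbon cathode, ZnBr2 (20 mol %), Bu4NBr (0.1 M), THF/DMF (4:1), 0 °C, 5 mA cm−2, 2.1 F mol−1 on 19 (1.2 equiv); aq NH4Cl work-up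
Reagents that add atoms: none
Why: Proposed new method: sacrificial-anode electroreductive zinc Barbier allylation of a 3-(bromomethyl)butenolide. Cathodic two-electron cleavage of the activated allylic C–Br bond, in the presence of divalent zinc released from the anode, gives allylzinc 20 at low steady-state concentration under anhydrous, non-basic conditions (which protects the β-hydroxy aldehyde). 20 adds through its γ-carbon (C7) to the aldehyde rather than the hindered ketone via a closed six-membered Zimmerman–Traxler transition state: attack anti to the C6 substituent sets C7, and the ring-locked E-type allyl geometry with an equatorial aldehyde residue is expected to give the 7,8-anti (8α) carbinol. Closest known chemistry: zinc-dust Barbier additions of bromomethylbutenolides to aldehydes, and sacrificial-anode electroallylation of carbonyls with simple allyl halides.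

Step 10
Reactants: 21 (4R,5S)-5-({[tert-butyl(dimethyl)silyl]oxy}methyl)-4-[(1S,3S)-1,3-dihydroxy-3,7-dimethyl-4-oxooct-7-en-1-yl]-3-methylideneoxolan-2-one; 22 angelic acid [(2Z)-2-methylbut-2-enoic acid]
Product: 23 (1R,3S)-1-[(2S,3R)-2-({[tert-butyl(dimethyl)silyl]oxy}methyl)-4-methylidene-5-oxooxolan-3-yl]-3-hydroxy-3,7-dimethyl-4-oxooct-7-en-1-yl (2Z)-2-methylbut-2-enoate
Conditions: PPh3, DIAD, toluene, −20 → 23 °C
Reagents that add atoms: none
Why: Mitsunobu esterification with SN2 inversion converts the 8α-carbinol into the 8β-angelate in one step; the tertiary C10 hydroxyl does not react and the neutral conditions keep the Z-enoate geometry.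

Step 11
Reactants: 23 (the silyl ether angelate)
Product: 24 (1R,3S)-3-hydroxy-1-[(2S,3R)-2-(hydroxymethyl)-4-methylidene-5-oxooxolan-3-yl]-3,7-dimethyl-4-oxooct-7-en-1-yl (2Z)-2-methylbut-2-enoate
Conditions: HF·pyridine, pyridine, THF, 0 → 23 °C
Reagents that add atoms: none
Why: Fluoride-mediated desilylation of the primary TBS ether under buffered conditions leaves the angelate, the methylene lactone and the tertiary alcohol intact.

Step 12
Reactants: 24 (the primary alcohol)
Product: 25 (1R,3S)-1-[(2S,3R)-2-formyl-4-methylidene-5-oxooxolan-3-yl]-3-hydroxy-3,7-dimethyl-4-oxooct-7-en-1-yl (2Z)-2-methylbut-2-enoate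
Conditions: Dess–Martin periodinane, NaHCO3, CH2Cl2, 0 °C
Reagents that add atoms: none
Why: Dess–Martin oxidation of the only primary alcohol (C8 is already esterified, so no lactol can form); buffered, non-basic conditions protect the epimerisable C6–H.

Step 13
Reactants: 25 (the C5 aldehyde)
Product: 26 (1R,3S)-1-[(2R,3R)-2-ethenyl-4-methylidene-5-oxooxolan-3-yl]-3-hydroxy-3,7-dimethyl-4-oxooct-7-en-1-yl (2Z)-2-methylbut-2-enoate
Conditions: CH2I2, Zn dust, Ti(OiPr)4, THF, 0 → 23 °C
Reagents that add atoms: diiodomethane, ICI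
Why: Takai methylenation (gem-dizinc/titanium reagent) is non-basic and aldehyde-selective, so the ketone, lactone, enoates and the C6 stereocentre are untouched (the C6 descriptor changes only through priorities).

Step 14
Reactants: 26 (the seco-diene)
Product: 27 (3aR,4R,6S,10Z,11aR)-6-hydroxy-6,10-dimethyl-3-methylidene-2,7-dioxo-2,3,3a,4,5,6,7,8,9,11a-decahydrocyclodeca[b]furan-4-yl (2Z)-2-methylbut-2-enoate (target)
Conditions: RuCl2(=CHPh)(PCy3)(H2IMes) (second-generation Grubbs catalyst, 10 mol %), toluene (1 mM), 80 °C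
Reagents that add atoms: none
Why: Ring-closing metathesis between the vinyl group and the 1,1-disubstituted olefin closes the ten-membered ring; at this ring size the cis (Z) trisubstituted cycloalkene is expected to be the less strained isomer, and the electron-poor methylene-lactone and angelate olefins do not engage.

## Compound list

1 | (R)-lactic acid | C[C@@H](O)C(=O)O | starting material
2 | pivaldehyde | CC(C)(C)C=O | starting material
3 | (2R,5R)-2-tert-butyl-5-methyl-1,3-dioxolan-4-one | C[C@H]1O[C@@H](C(C)(C)C)OC1=O | intermediate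
4 | ethylene sulfate (1,3,2-dioxathiolane 2,2-dioxide) | O=S1(=O)OCCO1 | starting material
5 | lithium (2R)-2-tert-butyl-5-methyl-1,3-dioxol-4-olate | CC1=C([O-])O[C@H](C(C)(C)C)O1.[Li+] | intermediate
6 | lithium 2-[(2R,4S)-2-tert-butyl-4-methyl-5-oxo-1,3-dioxolan-4-yl]ethyl sulfate | C[C@@]1(CCOS(=O)(=O)[O-])O[C@@H](C(C)(C)C)OC1=O.[Li+] | intermediate
7 | (2R,5S)-2-tert-butyl-5-(2-hydroxyethyl)-5-methyl-1,3-dioxolan-4-one | C[C@@]1(CCO)O[C@@H](C(C)(C)C)OC1=O | intermediate
8 | (3S)-3-hydroxy-3-methyloxolan-2-one | O=C1OCC[C@]1(C)O | intermediate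
9 | 4-bromo-2-methylbut-1-ene | C=C(C)CCBr | starting material
10 | 3-methylbut-3-enyllithium | [Li]CCC(C)=C | intermediate
11 | (3S)-1,3-dihydroxy-3,7-dimethyloct-7-en-4-one | OCC[C@](C)(O)C(=O)CCC(C)=C | intermediate
12 | (3S)-3-hydroxy-3,7-dimethyl-4-oxooct-7-enal | O=CC[C@](C)(O)C(=O)CCC(C)=C | intermediate
13 | (R)-2,2-dimethyl-1,3-dioxolane-4-carbaldehyde | O=C[C@H]1COC(C)(C)O1 | starting material
14 | methyl acrylate | C=CC(=O)OC | starting material
15 | methyl 2-{[(4R)-2,2-dimethyl-1,3-dioxolan-4-yl](hydroxy)methyl}prop-2-enoate | C=C(C(=O)OC)C(O)[C@H]1COC(C)(C)O1 | intermediate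
16 | methyl (4R)-3,4,5-trihydroxy-2-methylidenepentanoate | C=C(C(=O)OC)C(O)[C@H](O)CO | intermediate
17 | (5R)-4-hydroxy-5-(hydroxymethyl)-3-methylideneoxolan-2-one | C=C1C(O)[C@@H](CO)OC1=O | intermediate
18 | (5R)-5-({[tert-butyl(dimethyl)silyl]oxy}methyl)-4-hydroxy-3-methylideneoxolan-2-one | C=C1C(O)[C@@H](CO[Si](C)(C)C(C)(C)C)OC1=O | intermediate
19 | (5S)-3-(bromomethyl)-5-({[tert-butyl(dimethyl)silyl]oxy}methyl)furan-2(5H)-one | O=C1O[C@H](CO[Si](C)(C)C(C)(C)C)C=C1CBr | intermediate
20 | {[(5S)-5-({[tert-butyl(dimethyl)silyl]oxy}methyl)-2-oxo-2,5-dihydrofuran-3-yl]methyl}zinc bromide | O=C1O[C@H](CO[Si](C)(C)C(C)(C)C)C=C1C[Zn]Br | intermediate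
21 | (4R,5S)-5-({[tert-butyl(dimethyl)silyl]oxy}methyl)-4-[(1S,3S)-1,3-dihydroxy-3,7-dimethyl-4-oxooct-7-en-1-yl]-3-methylideneoxolan-2-one | C=C1C(=O)O[C@H](CO[Si](C)(C)C(C)(C)C)[C@H]1[C@@H](O)C[C@](C)(O)C(=O)CCC(C)=C | intermediate
22 | angelic acid, (2Z)-2-methylbut-2-enoic acid | C/C=C(/C)C(=O)O | starting material
23 | (1R,3S)-1-[(2S,3R)-2-({[tert-butyl(dimethyl)silyl]oxy}methyl)-4-methylidene-5-oxooxolan-3-yl]-3-hydroxy-3,7-dimethyl-4-oxooct-7-en-1-yl (2Z)-2-methylbut-2-enoate | C=C1C(=O)O[C@H](CO[Si](C)(C)C(C)(C)C)[C@H]1[C@H](OC(=O)/C(C)=C\C)C[C@](C)(O)C(=O)CCC(C)=C | intermediate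
24 | (1R,3S)-3-hydroxy-1-[(2S,3R)-2-(hydroxymethyl)-4-methylidene-5-oxooxolan-3-yl]-3,7-dimethyl-4-oxooct-7-en-1-yl (2Z)-2-methylbut-2-enoate | C=C1C(=O)O[C@H](CO)[C@H]1[C@H](OC(=O)/C(C)=C\C)C[C@](C)(O)C(=O)CCC(C)=C | intermediate
25 | (1R,3S)-1-[(2S,3R)-2-formyl-4-methylidene-5-oxooxolan-3-yl]-3-hydroxy-3,7-dimethyl-4-oxooct-7-en-1-yl (2Z)-2-methylbut-2-enoate | C=C1C(=O)O[C@H](C=O)[C@H]1[C@H](OC(=O)/C(C)=C\C)C[C@](C)(O)C(=O)CCC(C)=C | intermediate
26 | (1R,3S)-1-[(2R,3R)-2-ethenyl-4-methylidene-5-oxooxolan-3-yl]-3-hydroxy-3,7-dimethyl-4-oxooct-7-en-1-yl (2Z)-2-methylbut-2-enoate | C=C1C(=O)O[C@H](C=C)[C@H]1[C@H](OC(=O)/C(C)=C\C)C[C@](C)(O)C(=O)CCC(C)=C | intermediate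
27 | (3aR,4R,6S,10Z,11aR)-6-hydroxy-6,10-dimethyl-3-methylidene-2,7-dioxo-2,3,3a,4,5,6,7,8,9,11a-decahydrocyclodeca[b]furan-4-yl (2Z)-2-methylbut-2-enoate | C=C1C(=O)O[C@@H]2/C=C(/C)CCC(=O)[C@@](C)(O)C[C@@H](OC(=O)/C(C)=C\C)[C@@H]12 | target

## Step count and risks

Total: 14 steps. Longest linear sequence: 10 steps (1–4, then 9–14; the branch 5–8, then 9–14 is equally long).

The three steps most likely to fail:

**Step 9 (proposed electrochemical Barbier).** Risks are competing reduction or homocoupling of 19, addition to the ketone, and an unexpected sense at C8. The fallback sets out from 19 and returns at 21. Palladium-catalysed borylation of 19 with bis(pinacolato)diboron (Pd2(dba)3, DMSO, 50 °C) gives the allylboronate F1. Allylboration of 12 with F1 (toluene, 60 °C, or Sc(OTf)3 as catalyst) passes through the same closed chair and gives 21 after aqueous work-up. This is known chemistry of 2-alkoxycarbonyl allylboronates.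

**Step 10 (Mitsunobu on a hindered carbinol).** Risks are slow reaction, elimination, or partial angelate-to-tiglate isomerisation. The fallback sets out from 21 and returns at 23. Mitsunobu inversion with the more acidic chloroacetic acid (PPh3, DIAD) gives the 8β-chloroacetate F2. Thiourea and NaHCO3 in ethanol cleave it to the 8β-alcohol F3. F3 is acylated with retention by the mixed anhydride of 22 and 2,4,6-trichlorobenzoyl chloride (Et3N, toluene, 75 °C) to give 23.

**Step 14 (ten-membered ring-closing metathesis).** Risks are oligomerisation or E/Z mixtures. The fallback sets out from 21 and returns at 27; it closes the ring on a conformationally locked substrate and inverts C8 last. 21 is converted with 2-methoxypropene and PPTS into the 8,10-acetonide F4. HF·pyridine gives the primary alcohol F5, Dess–Martin oxidation the aldehyde F6, and Takai methylenation the diene F7. Metathesis with the same ruthenium catalyst gives the macrocyclic acetonide F8, and 80% aqueous acetic acid at 40 °C frees the 8α,10-diol F9. Mitsunobu esterification of F9 with 22 (PPh3, DIAD) gives 27.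

## Further compounds

F1 | step 9 | (5S)-5-({[tert-butyl(dimethyl)silyl]oxy}methyl)-3-[(4,4,5,5-tetramethyl-1,3,2-dioxaborolan-2-yl)methyl]furan-2(5H)-one | O=C1O[C@H](CO[Si](C)(C)C(C)(C)C)C=C1CB2OC(C)(C)C(C)(C)O2
F2 | step 10 | (1R,3S)-1-[(2S,3R)-2-({[tert-butyl(dimethyl)silyl]oxy}methyl)-4-methylidene-5-oxooxolan-3-yl]-3-hydroxy-3,7-dimethyl-4-oxooct-7-en-1-yl chloroacetate | C=C1C(=O)O[C@H](CO[Si](C)(C)C(C)(C)C)[C@H]1[C@H](OC(=O)CCl)C[C@](C)(O)C(=O)CCC(C)=C
F3 | step 10 | (4R,5S)-5-({[tert-butyl(dimethyl)silyl]oxy}methyl)-4-[(1R,3S)-1,3-dihydroxy-3,7-dimethyl-4-oxooct-7-en-1-yl]-3-methylideneoxolan-2-one | C=C1C(=O)O[C@H](CO[Si](C)(C)C(C)(C)C)[C@H]1[C@H](O)C[C@](C)(O)C(=O)CCC(C)=C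
F4 | step 14 | (4R,5S)-5-({[tert-butyl(dimethyl)silyl]oxy}methyl)-3-methylidene-4-[(4S,6S)-2,2,6-trimethyl-6-(4-methylpent-4-enoyl)-1,3-dioxan-4-yl]oxolan-2-one | C=C1C(=O)O[C@H](CO[Si](C)(C)C(C)(C)C)[C@H]1[C@@H]2C[C@](C)(OC(C)(C)O2)C(=O)CCC(C)=C
F5 | step 14 | (4R,5S)-5-(hydroxymethyl)-3-methylidene-4-[(4S,6S)-2,2,6-trimethyl-6-(4-methylpent-4-enoyl)-1,3-dioxan-4-yl]oxolan-2-one | C=C1C(=O)O[C@H](CO)[C@H]1[C@@H]2C[C@](C)(OC(C)(C)O2)C(=O)CCC(C)=C
F6 | step 14 | (2S,3R)-4-methylidene-5-oxo-3-[(4S,6S)-2,2,6-trimethyl-6-(4-methylpent-4-enoyl)-1,3-dioxan-4-yl]oxolane-2-carbaldehyde | C=C1C(=O)O[C@H](C=O)[C@H]1[C@@H]2C[C@](C)(OC(C)(C)O2)C(=O)CCC(C)=C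
F7 | step 14 | (4R,5R)-5-ethenyl-3-methylidene-4-[(4S,6S)-2,2,6-trimethyl-6-(4-methylpent-4-enoyl)-1,3-dioxan-4-yl]oxolan-2-one | C=C1C(=O)O[C@H](C=C)[C@H]1[C@@H]2C[C@](C)(OC(C)(C)O2)C(=O)CCC(C)=C
F8 | step 14 | 8,10-O-isopropylidene acetal of (4Z)-8α,10-dihydroxy-1-oxogermacra-4,11(13)-dien-12,6α-olide | C=C1C(=O)O[C@@H]2/C=C(/C)CCC(=O)[C@]3(C)C[C@H](OC(C)(C)O3)[C@@H]12
F9 | step 14 | (3aR,4S,6S,10Z,11aR)-4,6-dihydroxy-6,10-dimethyl-3-methylidene-3a,4,5,6,8,9-hexahydrocyclodeca[b]furan-2,7(3H,11aH)-dione | C=C1C(=O)O[C@@H]2/C=C(/C)CCC(=O)[C@@](C)(O)C[C@H](O)[C@@H]12
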